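**Plan**

Numbering used below: carbocycle C1–C6 (C1 carries the oxane, C4 = CMeCl, C5 = CHBr); oxane carbons C7 (OCMe), C8 (CHOH), C9, C10 (CHBr), C11 (CMe2).
Retrosynthesis: C4–Cl and C5–Br go back to a cis-4,5-diol (cyclic sulfate; the C4 oxygen from a formyl group by Baeyer–Villiger oxidation). The oxane is opened at O–C11/C10–Br to a C7 alcohol and a C10=C11 alkene, and C1–H goes back to a C1=C6 alkene. The cyclohexene is then cut at C2–C3 and C4–C5 into a 1-silyloxy-3-alkyl diene and methacrolein, and the diene is cut at C5 (DMF), C2 (cuprate methyl), C7–C1 (acetylide), C7–CH3 and C9–C10 back to methyl (R)-glycidate.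
Forward order: the acyclic C7–C11 chain is made first, the carbocycle arises in the cycloaddition (step 8), the oxane closes in step 10, and the ring halogens come last.
Stereochemistry: C8 is bought; C7 comes from chelation-controlled alkynylation; C4 and C5 from the catalyst-controlled endo cycloaddition; C1 from hydrogenation directed by the C5 hydroxyl; C10 from a chair bromoetherification; bromide enters C5 with inversion and chloride enters C4 with retention.
Enabling feature: in the carbocycle the heteroatom-bearing C4 and C5 are adjacent and the branch at C1 lies 1,3 to C5 and 1,4 to C4. This is the ortho/para pattern of a 1-oxy-3-alkyl-buta-1,3-diene (C5=C6–C1=C2) adding to a 2-methyl enal (C3=C4), so one [4+2] event builds the ring with oxygen handles on C4 and C5 and a C1=C6 alkene beside the C5 hydroxyl.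

Key step: step 8

Step 1
Reactants: 1 methyl (2R)-oxirane-2-carboxylate; 2 (2-methylprop-1-en-1-yl)magnesium bromide
Product: 3 methyl (2R)-2-hydroxy-5-methylhex-4-enoate
Conditions: CuBr·SMe2 (10 mol%), THF, −60 → −30 °C; aq. NH4Cl
Reagents that add atoms: none
Why: Copper-catalysed Grignard opening of a terminal epoxide (SN2 at the unsubstituted carbon, the later C9), which leaves the bought (R) centre, the later C8, untouched.

Step 2
Reactants: 3 methyl (2R)-2-hydroxy-5-methylhex-4-enoate
Product: 5 (3R)-3-hydroxy-6-methylhept-5-en-2-one, via N-methoxy-N-methylamide 4 (not isolated)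
Conditions: MeNH(OMe)·HCl, iPrMgCl, THF, −20 °C; then MeMgBr, −20 → 0 °C
Reagents that add atoms: methylmagnesium bromide, C[Mg]Br
Why: Weinreb ketone synthesis in one pot: the magnesium amide converts the ester into amide 4, whose magnesium chelate accepts only one methyl, and the α-alkoxide centre C8 should not be enolised under these conditions.

Step 3
Reactants: 5 (3R)-3-hydroxy-6-methylhept-5-en-2-one; 6 ethynylmagnesium bromide
Product: 7 (3R,4R)-3,7-dimethyloct-6-en-1-yne-3,4-diol
Conditions: HC≡CMgBr (3.5 equiv), THF, −78 → −20 °C; aq. NH4Cl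
Reagents that add atoms: none
Why: Chelation-controlled Grignard addition: the magnesium alkoxide at C8 and the ketone oxygen form a five-membered chelate and the acetylide enters from the face flanked by hydrogen instead of the prenyl CH2, which should set C7 as R (3R in 7).

Step 4
Reactants: 7 (3R,4R)-3,7-dimethyloct-6-en-1-yne-3,4-diol
Product: 9 (3R,4R)-3,7-dimethyl-3-(triethylsilyloxy)-4-(triisopropylsilyloxy)oct-6-en-1-yne, via mono-TIPS ether 8 (not isolated)
Conditions: TIPSOTf (1.05 equiv), 2,6-lutidine, CH2Cl2, −78 → 0 °C; then TESOTf, 0 °C → rt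
Reagents that add atoms: triisopropylsilyl triflate, CC(C)[Si](OS(=O)(=O)C(F)(F)F)(C(C)C)C(C)C; triethylsilyl triflate, CC[Si](CC)(CC)OS(=O)(=O)C(F)(F)F
Why: Silyl ether formation in two stages: the bulky triisopropylsilyl triflate should take only the secondary C8 hydroxyl, then triethylsilyl triflate caps the tertiary propargylic C7 hydroxyl, which later prevents lactol formation and keeps the alcohol away from the boron catalyst.

Step 5
Reactants: 9 (3R,4R)-3,7-dimethyl-3-(triethylsilyloxy)-4-(triisopropylsilyloxy)oct-6-en-1-yne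
Product: 11 (4R,5R)-4,8-dimethyl-4-(triethylsilyloxy)-5-(triisopropylsilyloxy)non-7-en-2-ynal, via lithium acetylide 10 (not isolated)
Conditions: nBuLi, THF, −78 °C; then DMF, −78 → 0 °C; poured into aq. KH2PO4
Reagents that add atoms: N,N-dimethylformamide, CN(C)C=O
Why: Formylation of a lithium acetylide with DMF, the hemiaminal alkoxide surviving until the buffered quench, adds C5 (the future CHBr carbon) at the aldehyde oxidation level.

Step 6
Reactants: 11 (4R,5R)-4,8-dimethyl-4-(triethylsilyloxy)-5-(triisopropylsilyloxy)non-7-en-2-ynal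
Product: 12 (2Z,4R,5R)-3,4,8-trimethyl-4-(triethylsilyloxy)-5-(triisopropylsilyloxy)nona-2,7-dienal
Conditions: Me2CuLi (from MeLi and CuI), Et2O, −78 °C; aq. NH4Cl
Reagents that add atoms: lithium dimethylcuprate, [Li+].C[Cu-]C
Why: Conjugate (1,4-) addition of lithium dimethylcuprate to the ynal brings in the methyl that becomes ring C2; syn-carbocupration should give mainly the Z enal, and this geometry is erased in step 7.

Step 7
Reactants: 12 (2Z,4R,5R)-3,4,8-trimethyl-4-(triethylsilyloxy)-5-(triisopropylsilyloxy)nona-2,7-dienal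
Product: 13 (1E,4R,5R)-4,8-dimethyl-3-methylidene-1,4-bis(triethylsilyloxy)-5-(triisopropylsilyloxy)nona-1,7-diene
Conditions: TESOTf, Et3N, Et2O, −78 → 0 °C
Reagents that add atoms: triethylsilyl triflate, CC[Si](CC)(CC)OS(=O)(=O)C(F)(F)F
Why: Silyl dienol ether formation by O-silylation and γ-deprotonation (vinylogous enolisation), for which only the new methyl offers hydrogens; the s-trans enal should give the (1E) dienol ether needed for the cycloaddition.

Step 8
Reactants: 13 (1E,4R,5R)-4,8-dimethyl-3-methylidene-1,4-bis(triethylsilyloxy)-5-(triisopropylsilyloxy)nona-1,7-diene; 14 2-methylprop-2-enal (methacrolein)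
Product: 16 (1S,2R)-2-hydroxy-4-[(2R,3R)-2-hydroxy-6-methyl-3-(triisopropylsilyloxy)hept-5-en-2-yl]-1-methylcyclohex-3-ene-1-carbaldehyde, via silylated cycloadduct 15 (not isolated)
Conditions: (S)-oxazaborolidinium triflimide [(S)-3,3-diphenyl-1-(2-methylphenyl)tetrahydro-1H,3H-pyrrolo[1,2-c][1,3,2]oxazaborole protonated by (CF3SO2)2NH] (20 mol%), CH2Cl2, −78 °C; then HF·pyridine, pyridine, THF, 0 °C
Reagents that add atoms: none
Why: A concerted, asynchronous, normal-electron-demand [4+2] cycloaddition (Diels–Alder reaction) between the electron-rich s-cis silyloxy diene and the enal whose formyl oxygen is bound to the chiral boron cation forms C2–C3 and C5–C4 in one event; the closest known reaction type is the oxazaborolidinium-catalysed Diels–Alder reaction of 2-substituted acroleins with silyloxy dienes. The carbocycle (C1–C6) closes by suprafacial addition of the dienophile across the diene termini C2 and C5, and no other ring is formed. The quaternary centre C4 is set by the catalyst, which shields one face of the bound s-trans enal so that the diene adds to the Cα-Re face (expected for the (S)-catalyst from the accepted formyl C–H···O binding model; its mirror image would serve otherwise), and C5 is set relative to C4 by the (E)-geometry of the dienol ether together with the endo position of the formyl group, which places formyl and silyloxy cis. The step needs regioselectivity, secured because the 1-silyloxy and the 3-alkyl group both enlarge the HOMO coefficient at C2 so that C2 bonds to the β-carbon and the oxygen-bearing C5 to the α-carbon, and chemoselectivity over the isolated C10=C11 alkene, secured by the much higher reactivity of the silyloxy diene, whose bulky C1 substituent also favours the reactive s-cis form. The buffered fluoride work-up then removes both triethylsilyl groups and leaves the triisopropylsilyl ether.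

Step 9
Reactants: 16 (1S,2R)-2-hydroxy-4-[(2R,3R)-2-hydroxy-6-methyl-3-(triisopropylsilyloxy)hept-5-en-2-yl]-1-methylcyclohex-3-ene-1-carbaldehyde
Product: 17 (1S,2R,4S)-2-hydroxy-4-[(2R,3R)-2-hydroxy-6-methyl-3-(triisopropylsilyloxy)hept-5-en-2-yl]-1-methylcyclohexane-1-carbaldehyde
Conditions: [Rh(nbd)(dppb)]BF4 (10 mol%), H2 (60 atm), CH2Cl2, rt
Reagents that add atoms: none
Why: Hydroxyl-directed homogeneous hydrogenation with a cationic monovalent rhodium diphosphine complex: the ring hydroxyl at C5 (and the freely rotating C7 hydroxyl, which can reach the same face) bind rhodium so that hydrogen adds to C1=C6 from the C5–OH face, making C1–H cis to C5–OH, while the undirected trisubstituted C10=C11 alkene should not be reduced by this catalyst type.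

Step 10
Reactants: 17 (1S,2R,4S)-2-hydroxy-4-[(2R,3R)-2-hydroxy-6-methyl-3-(triisopropylsilyloxy)hept-5-en-2-yl]-1-methylcyclohexane-1-carbaldehyde
Product: 18 (1S,2R,4S)-4-[(2R,3R,5R)-5-bromo-2,6,6-trimethyl-3-(triisopropylsilyloxy)oxan-2-yl]-2-hydroxy-1-methylcyclohexane-1-carbaldehyde
Conditions: 2,4,4,6-tetrabromocyclohexa-2,5-dienone (TBCO), MeNO2, 0 °C, dark
Reagents that add atoms: 2,4,4,6-tetrabromocyclohexa-2,5-dien-1-one, O=C1C(Br)=CC(Br)(Br)C=C1Br
Why: Bromoetherification (6-endo halo-cyclisation): the bromonium ion at C10=C11 is opened anti at the more substituted C11 by the tertiary C7 hydroxyl through a chair in which bromine and the cyclohexyl group are equatorial, the C7 methyl is axial and the bulky silyloxy group is axial (anti to that methyl, one gauche contact instead of two), which should set C10 as R, while the hindered silyl ether oxygen at C8 should not compete by 5-endo closure.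

Step 11
Reactants: 18 (1S,2R,4S)-4-[(2R,3R,5R)-5-bromo-2,6,6-trimethyl-3-(triisopropylsilyloxy)oxan-2-yl]-2-hydroxy-1-methylcyclohexane-1-carbaldehyde
Product: 20 (1S,2R,4S)-4-[(2R,3R,5R)-5-bromo-2,6,6-trimethyl-3-(triisopropylsilyloxy)oxan-2-yl]-1-methylcyclohexane-1,2-diol, via formate 19 (not isolated)
Conditions: mCPBA, NaHCO3, CH2Cl2, 0 °C → rt; then K2CO3, MeOH, 0 °C
Reagents that add atoms: 3-chloroperoxybenzoic acid, OOC(=O)c1cccc(Cl)c1
Why: Baeyer–Villiger oxidation of an aldehyde on a quaternary carbon, in which the tertiary alkyl group migrates with retention to give formate 19, followed by methanolysis to the cis-4,5-diol.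

Step 12
Reactants: 20 (1S,2R,4S)-4-[(2R,3R,5R)-5-bromo-2,6,6-trimethyl-3-(triisopropylsilyloxy)oxan-2-yl]-1-methylcyclohexane-1,2-diol
Product: 22 cyclic sulfate (1,3,2-dioxathiolane 2,2-dioxide) of diol 20, via cyclic sulfite 21 (not isolated)
Conditions: SOCl2, Et3N, CH2Cl2, 0 °C; then RuCl3 (cat.), NaIO4, MeCN/CCl4/H2O, 0 °C
Reagents that add atoms: thionyl chloride, O=S(Cl)Cl; sodium periodate NaIO4, [Na+].[O-][I](=O)(=O)=O
Why: Cyclic sulfite formation and RuO4-catalysed oxidation to the cyclic sulfate, a well-precedented activation of a cis-1,2-diol that changes no stereocentre.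

Step 13
Reactants: 22 cyclic sulfate of diol 20
Product: 24 (1S,2S,4S)-2-bromo-4-[(2R,3R,5R)-5-bromo-2,6,6-trimethyl-3-(triisopropylsilyloxy)oxan-2-yl]-1-methylcyclohexan-1-ol, via lithium bromo sulfate 23 (not isolated)
Conditions: LiBr, THF, 40 °C; then H2SO4 (cat.), H2O (1–2 equiv), THF, rt
Reagents that add atoms: lithium bromide, [Li+].[Br-]
Why: SN2 opening of the cyclic sulfate by bromide at the secondary carbon C5 with inversion (bromine ends equatorial, cis to the C1 substituent), then acid hydrolysis of the sulfate monoester at sulfur, which keeps C4 and gives the trans-bromohydrin.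

Step 14
Reactants: 24 (1S,2S,4S)-2-bromo-4-[(2R,3R,5R)-5-bromo-2,6,6-trimethyl-3-(triisopropylsilyloxy)oxan-2-yl]-1-methylcyclohexan-1-ol
Product: 25 {[(2R,3R,5R)-5-bromo-2-[(1S,3S,4S)-3-bromo-4-chloro-4-methylcyclohexyl]-2,6,6-trimethyloxan-3-yl]oxy}tri(propan-2-yl)silane
Conditions: SOCl2, CH2Cl2, −20 → 0 °C, no base
Reagents that add atoms: thionyl chloride, O=S(Cl)Cl
Why: Chlorodehydroxylation of a tertiary alcohol through its chlorosulfite with internal return (SNi, frontside delivery of chloride within the ion pair), which should give retention at C4; without base there is no SN2 or E2 pathway, and in the chair locked by the equatorial oxanyl group the equatorial C5–Br bond is gauche to the breaking C4–O bond, so the bromine should not bridge and migrate.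

Step 15
Reactants: 25 {[(2R,3R,5R)-5-bromo-2-[(1S,3S,4S)-3-bromo-4-chloro-4-methylcyclohexyl]-2,6,6-trimethyloxan-3-yl]oxy}tri(propan-2-yl)silane
Product: 26 caespitol, (2R,3R,5R)-5-bromo-2-[(1S,3S,4S)-3-bromo-4-chloro-4-methylcyclohexyl]-2,6,6-trimethyloxan-3-ol
Conditions: HF·pyridine, THF, 0 °C → rt
Reagents that add atoms: none
Why: Fluoride-mediated cleavage of the silyl ether (desilylation) under mildly acidic conditions that should leave the tertiary chloride, both secondary bromides and the oxane untouched.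

**Compound list**

1 | methyl (2R)-oxirane-2-carboxylate | COC(=O)[C@H]1CO1 | starting material
2 | (2-methylprop-1-en-1-yl)magnesium bromide | CC(C)=C[Mg]Br | starting material
3 | methyl (2R)-2-hydroxy-5-methylhex-4-enoate | COC(=O)[C@H](O)CC=C(C)C | intermediate
4 | (2R)-2-hydroxy-N-methoxy-N,5-dimethylhex-4-enamide | CON(C)C(=O)[C@H](O)CC=C(C)C | intermediate
5 | (3R)-3-hydroxy-6-methylhept-5-en-2-one | CC(=O)[C@H](O)CC=C(C)C | intermediate
6 | ethynylmagnesium bromide | C#C[Mg]Br | starting material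
7 | (3R,4R)-3,7-dimethyloct-6-en-1-yne-3,4-diol | O[C@](C)(C#C)[C@H](O)CC=C(C)C | intermediate
8 | (3R,4R)-3,7-dimethyl-4-(triisopropylsilyloxy)oct-6-en-1-yn-3-ol | O[C@](C)(C#C)[C@H](O[Si](C(C)C)(C(C)C)C(C)C)CC=C(C)C | intermediate
9 | (3R,4R)-3,7-dimethyl-3-(triethylsilyloxy)-4-(triisopropylsilyloxy)oct-6-en-1-yne | CC[Si](CC)(CC)O[C@](C)(C#C)[C@H](O[Si](C(C)C)(C(C)C)C(C)C)CC=C(C)C | intermediate
10 | [(3R,4R)-3,7-dimethyl-3-(triethylsilyloxy)-4-(triisopropylsilyloxy)oct-6-en-1-yn-1-yl]lithium | CC[Si](CC)(CC)O[C@](C)(C#C[Li])[C@H](O[Si](C(C)C)(C(C)C)C(C)C)CC=C(C)C | intermediate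
11 | (4R,5R)-4,8-dimethyl-4-(triethylsilyloxy)-5-(triisopropylsilyloxy)non-7-en-2-ynal | CC[Si](CC)(CC)O[C@](C)(C#CC=O)[C@H](O[Si](C(C)C)(C(C)C)C(C)C)CC=C(C)C | intermediate
12 | (2Z,4R,5R)-3,4,8-trimethyl-4-(triethylsilyloxy)-5-(triisopropylsilyloxy)nona-2,7-dienal | CC[Si](CC)(CC)O[C@](C)(/C(C)=C\C=O)[C@H](O[Si](C(C)C)(C(C)C)C(C)C)CC=C(C)C | intermediate
13 | (1E,4R,5R)-4,8-dimethyl-3-methylidene-1,4-bis(triethylsilyloxy)-5-(triisopropylsilyloxy)nona-1,7-diene | CC[Si](CC)(CC)O[C@](C)(C(=C)/C=C/O[Si](CC)(CC)CC)[C@H](O[Si](C(C)C)(C(C)C)C(C)C)CC=C(C)C | intermediate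
14 | 2-methylprop-2-enal (methacrolein) | CC(=C)C=O | starting material
15 | (1S,2R)-1-methyl-2-(triethylsilyloxy)-4-[(2R,3R)-6-methyl-2-(triethylsilyloxy)-3-(triisopropylsilyloxy)hept-5-en-2-yl]cyclohex-3-ene-1-carbaldehyde | CC[Si](CC)(CC)O[C@](C)(C1CC[C@](C)(C=O)[C@H](O[Si](CC)(CC)CC)C=1)[C@H](O[Si](C(C)C)(C(C)C)C(C)C)CC=C(C)C | intermediate
16 | (1S,2R)-2-hydroxy-4-[(2R,3R)-2-hydroxy-6-methyl-3-(triisopropylsilyloxy)hept-5-en-2-yl]-1-methylcyclohex-3-ene-1-carbaldehyde | O[C@](C)(C1CC[C@](C)(C=O)[C@H](O)C=1)[C@H](O[Si](C(C)C)(C(C)C)C(C)C)CC=C(C)C | intermediate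
17 | (1S,2R,4S)-2-hydroxy-4-[(2R,3R)-2-hydroxy-6-methyl-3-(triisopropylsilyloxy)hept-5-en-2-yl]-1-methylcyclohexane-1-carbaldehyde | O[C@](C)([C@H]1CC[C@](C)(C=O)[C@H](O)C1)[C@H](O[Si](C(C)C)(C(C)C)C(C)C)CC=C(C)C | intermediate
18 | (1S,2R,4S)-4-[(2R,3R,5R)-5-bromo-2,6,6-trimethyl-3-(triisopropylsilyloxy)oxan-2-yl]-2-hydroxy-1-methylcyclohexane-1-carbaldehyde | CC1(C)O[C@](C)([C@H]2CC[C@](C)(C=O)[C@H](O)C2)[C@H](O[Si](C(C)C)(C(C)C)C(C)C)C[C@H]1Br | intermediate
19 | (1S,2R,4S)-4-[(2R,3R,5R)-5-bromo-2,6,6-trimethyl-3-(triisopropylsilyloxy)oxan-2-yl]-2-hydroxy-1-methylcyclohexyl formate | CC1(C)O[C@](C)([C@H]2CC[C@](C)(OC=O)[C@H](O)C2)[C@H](O[Si](C(C)C)(C(C)C)C(C)C)C[C@H]1Br | intermediate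
20 | (1S,2R,4S)-4-[(2R,3R,5R)-5-bromo-2,6,6-trimethyl-3-(triisopropylsilyloxy)oxan-2-yl]-1-methylcyclohexane-1,2-diol | CC1(C)O[C@](C)([C@H]2CC[C@](C)(O)[C@H](O)C2)[C@H](O[Si](C(C)C)(C(C)C)C(C)C)C[C@H]1Br | intermediate
21 | cyclic sulfite (1,3,2-dioxathiolane 2-oxide, either configuration at sulfur) of diol 20 | CC1(C)O[C@](C)([C@H]2CC[C@](C)(OS(=O)O3)[C@H]3C2)[C@H](O[Si](C(C)C)(C(C)C)C(C)C)C[C@H]1Br | intermediate
22 | cyclic sulfate (1,3,2-dioxathiolane 2,2-dioxide) of diol 20 | CC1(C)O[C@](C)([C@H]2CC[C@](C)(OS(=O)(=O)O3)[C@H]3C2)[C@H](O[Si](C(C)C)(C(C)C)C(C)C)C[C@H]1Br | intermediate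
23 | lithium (1S,2S,4S)-2-bromo-4-[(2R,3R,5R)-5-bromo-2,6,6-trimethyl-3-(triisopropylsilyloxy)oxan-2-yl]-1-methylcyclohexyl sulfate | CC1(C)O[C@](C)([C@H]2CC[C@](C)(OS(=O)(=O)[O-])[C@@H](Br)C2)[C@H](O[Si](C(C)C)(C(C)C)C(C)C)C[C@H]1Br.[Li+] | intermediate
24 | (1S,2S,4S)-2-bromo-4-[(2R,3R,5R)-5-bromo-2,6,6-trimethyl-3-(triisopropylsilyloxy)oxan-2-yl]-1-methylcyclohexan-1-ol | CC1(C)O[C@](C)([C@H]2CC[C@](C)(O)[C@@H](Br)C2)[C@H](O[Si](C(C)C)(C(C)C)C(C)C)C[C@H]1Br | intermediate
25 | {[(2R,3R,5R)-5-bromo-2-[(1S,3S,4S)-3-bromo-4-chloro-4-methylcyclohexyl]-2,6,6-trimethyloxan-3-yl]oxy}tri(propan-2-yl)silane | CC1(C)O[C@](C)([C@H]2CC[C@](C)(Cl)[C@@H](Br)C2)[C@H](O[Si](C(C)C)(C(C)C)C(C)C)C[C@H]1Br | intermediate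
26 | caespitol, (2R,3R,5R)-5-bromo-2-[(1S,3S,4S)-3-bromo-4-chloro-4-methylcyclohexyl]-2,6,6-trimethyloxan-3-ol | CC1(C)O[C@](C)([C@H]2CC[C@](C)(Cl)[C@@H](Br)C2)[C@H](O)C[C@H]1Br | target

**Step count and risks**

Total steps: 15. Longest linear sequence: 15 steps (1 → 26); the route is linear, with the commercial reactants 2, 6 and 14 joined in steps 1, 3 and 8.

Step 10 (bromoetherification). What may go wrong: closure at the less substituted alkene carbon (5-exo, giving an oxolane with a tertiary bromide), bromonium formation on the other alkene face within the chair (C10 epimer), or slow reaction of the hindered tertiary alcohol. Fallback, from 17: the ring is closed by oxymercuration instead. Hg(OCOCF3)2 in MeNO2 at −20 °C, then aq. KBr, should give the equatorial organomercury bromide F1; mercury electrophiles add reversibly and with a strong preference for oxygen at the more substituted carbon, so the most stable chair product should accumulate. Bromodemercuration with Br2 and LiBr in pyridine, which proceeds with retention in this medium, then gives 18.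

Step 14 (tertiary chloride). What may go wrong: loss of the chlorosulfite or of HCl to alkenes, or ionisation with bromine bridging that leads to the C4 epimer or to migration of the halogens. Fallback, from 20: the order of the halogens is reversed.
- Ac2O, DMAP and pyridine acetylate only the secondary C5 hydroxyl to give the hydroxy acetate F2.
- SOCl2 without base converts the tertiary alcohol, now without a neighbouring bromine, into the chloro acetate F3 by the same frontside collapse (the cis acetate cannot participate from the rear).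
- K2CO3 in MeOH gives the cis-chlorohydrin F4, which cannot close to an epoxide.
- Tf2O and pyridine give the chloro triflate F5, and Bu4NBr in toluene displaces the triflate at C5 with inversion to give 25.

Step 9 (directed hydrogenation). What may go wrong: reduction of the C10=C11 alkene, no reduction of the hindered ring alkene, or delivery of hydrogen to the wrong face through the C7 hydroxyl. Fallback, from 16: the order of ring closure and reduction is changed. TBCO in MeNO2 first closes the oxane to the bromo-oxanyl cyclohexene F6, in which no other alkene and no free C7 hydroxyl remain. The ring alkene is then hydrogenated under direction by the C5 hydroxyl with the more active [Ir(cod)(PCy3)(py)]PF6 (H2, CH2Cl2), which gives 18.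

Further compounds
F1 | step 10 | (1S,2R,4S)-4-[(2R,3R,5R)-5-(bromomercurio)-2,6,6-trimethyl-3-(triisopropylsilyloxy)oxan-2-yl]-2-hydroxy-1-methylcyclohexane-1-carbaldehyde | CC1(C)O[C@](C)([C@H]2CC[C@](C)(C=O)[C@H](O)C2)[C@H](O[Si](C(C)C)(C(C)C)C(C)C)C[C@H]1[Hg]Br
F2 | step 14 | (1R,2S,5S)-5-[(2R,3R,5R)-5-bromo-2,6,6-trimethyl-3-(triisopropylsilyloxy)oxan-2-yl]-2-hydroxy-2-methylcyclohexyl acetate | CC1(C)O[C@](C)([C@H]2CC[C@](C)(O)[C@H](OC(C)=O)C2)[C@H](O[Si](C(C)C)(C(C)C)C(C)C)C[C@H]1Br
F3 | step 14 | (1R,2S,5S)-5-[(2R,3R,5R)-5-bromo-2,6,6-trimethyl-3-(triisopropylsilyloxy)oxan-2-yl]-2-chloro-2-methylcyclohexyl acetate | CC1(C)O[C@](C)([C@H]2CC[C@](C)(Cl)[C@H](OC(C)=O)C2)[C@H](O[Si](C(C)C)(C(C)C)C(C)C)C[C@H]1Br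
F4 | step 14 | (1R,2S,5S)-5-[(2R,3R,5R)-5-bromo-2,6,6-trimethyl-3-(triisopropylsilyloxy)oxan-2-yl]-2-chloro-2-methylcyclohexan-1-ol | CC1(C)O[C@](C)([C@H]2CC[C@](C)(Cl)[C@H](O)C2)[C@H](O[Si](C(C)C)(C(C)C)C(C)C)C[C@H]1Br
F5 | step 14 | (1R,2S,5S)-5-[(2R,3R,5R)-5-bromo-2,6,6-trimethyl-3-(triisopropylsilyloxy)oxan-2-yl]-2-chloro-2-methylcyclohexyl trifluoromethanesulfonate | CC1(C)O[C@](C)([C@H]2CC[C@](C)(Cl)[C@H](OS(=O)(=O)C(F)(F)F)C2)[C@H](O[Si](C(C)C)(C(C)C)C(C)C)C[C@H]1Br
F6 | step 9 | (1S,2R)-4-[(2R,3R,5R)-5-bromo-2,6,6-trimethyl-3-(triisopropylsilyloxy)oxan-2-yl]-2-hydroxy-1-methylcyclohex-3-ene-1-carbaldehyde | CC1(C)O[C@](C)(C2CC[C@](C)(C=O)[C@H](O)C=2)[C@H](O[Si](C(C)C)(C(C)C)C(C)C)C[C@H]1Br
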